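**Plan**

- Numbering: the western core is numbered as benzo[6,7]cyclohepta[1,2,3-cd]benzofuran (C1 and C11b are the dihydrofuran CH's, C5a the ring-D carbon of the seven-membered ring, C6 the CH–OAr carbon, C7 the CH–aryl carbon). Ring D is the benzofuran benzo ring, ring B the other benzo ring.
- Retrosynthesis: the Z-alkene goes back to an alkyne and then to aryl triflate 10 plus a terminal alkyne (Sonogashira). The seven-membered ring is cut at C5a–C6, and the C6–OAr ether is cut by a Mitsunobu disconnection. C7–aryl and each dihydrobenzofuran C3–aryl bond come from rhodium conjugate arylation of a coumarin. Each dihydrobenzofuran C2–aryl bond comes from decarboxylative arylation.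
- Enabling feature: C6 is an O–CH carbon, so it can be generated as an α-aryloxyalkyl radical by loss of CO2 from an acid that a temporary ring-B lactone (O8–C(=O)–C6, absent from the target) delivers. C5a lies meta to both oxygens of ring D and is closed to Friedel–Crafts attack, but it is a phloroglucinol-type position whose oxygen can be carried as a triflate.
- Forward order: one coumarin triflate (3) gives the dihydrobenzofuran triflate 10 by arylation, bromination, ring contraction and decarboxylative arylation. Compound 10 is formylated on ring B, converted into a second coumarin, arylated at C7, hydroxylated and etherified; the lactone is opened and the seven-membered ring closed. Alkyne formation, Sonogashira coupling with a second molecule of 10, debenzylation and semi-hydrogenation finish the route.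
- Stereochemistry: C3 of both dihydrobenzofurans and C7 come from (R)-SEGPHOS/rhodium additions (reagent control). Both C2 centres are set trans to C3 by substrate control in the radical arylation. C6 is set in the ring closure, trans to the C7 aryl group. The Z-alkene comes from syn semi-hydrogenation.

Key step: step 14

Abbreviations in names: Bn = benzyl, triflyloxy = (trifluoromethanesulfonyl)oxy, DBF = the (2R,3R)-6-(benzyloxy)-2-[4-(benzyloxy)phenyl]-4-(triflyloxy)-2,3-dihydro-1-benzofuran-3-yl group.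

Remark: the configuration at the aryloxy-bearing carbon of 20–22 is written as formed but is assumed to be of no consequence, because this carbon becomes a planar radical in step 14.

**Route**

Step 1
Reactants: 1 5,7-dihydroxy-2H-chromen-2-one
Product: 2 7-(benzyloxy)-5-hydroxy-2H-chromen-2-one
Conditions: BnBr (1.0 equiv), K2CO3 (1.1 equiv), acetone, rt
Reagents that add atoms: benzyl bromide, BrCc1ccccc1
Why: Williamson etherification; the 7-hydroxyl, more acidic (para-type vinylogous acid of the lactone carbonyl) and free of the peri contact with C4–H, should react first, and any 5-benzyl or dibenzyl ether is removed by crystallisation.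

Step 2
Reactants: 2 7-(benzyloxy)-5-hydroxy-2H-chromen-2-one
Product: 3 7-(benzyloxy)-2-oxo-2H-chromen-5-yl trifluoromethanesulfonate
Conditions: Tf2O, pyridine, CH2Cl2, 0 °C
Reagents that add atoms: trifluoromethanesulfonic anhydride, O=S(=O)(OS(=O)(=O)C(F)(F)F)C(F)(F)F
Why: Sulfonylation of the remaining phenol; the triflate is at once a small peri substituent, a deactivating group for ring D in step 7 and the latent coupling handle at C4 of both dihydrobenzofurans.

Step 3
Reactants: 3 7-(benzyloxy)-2-oxo-2H-chromen-5-yl trifluoromethanesulfonate; 4 [3,5-bis(benzyloxy)phenyl]boronic acid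
Product: 5 (4R)-7-(benzyloxy)-4-[3,5-bis(benzyloxy)phenyl]-2-oxo-3,4-dihydro-2H-chromen-5-yl trifluoromethanesulfonate
Conditions: Rh(acac)(C2H4)2 (3 mol%), (R)-SEGPHOS (3.3 mol%), dioxane/H2O 10:1, 60 °C
Reagents that add atoms: none
Why: Hayashi–Miyaura asymmetric 1,4-addition of an arylboronic acid to a coumarin; the (R)-SEGPHOS arylrhodium species should add to the face that gives the (R)-4-arylchroman-2-one (the later C3 of the dihydrobenzofuran), and monovalent rhodium leaves the aryl triflate untouched.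

Step 4
Reactants: 5 (4R)-7-(benzyloxy)-4-[3,5-bis(benzyloxy)phenyl]-2-oxo-3,4-dihydro-2H-chromen-5-yl trifluoromethanesulfonate
Product: 7 (3S,4R)-7-(benzyloxy)-4-[3,5-bis(benzyloxy)phenyl]-3-bromo-2-oxo-3,4-dihydro-2H-chromen-5-yl trifluoromethanesulfonate (3,4-trans), via lithium enolate 6 (not isolated)
Conditions: LiN(SiMe3)2, THF, −78 °C; then NBS, −78 °C; NH4Cl
Reagents that add atoms: N-bromosuccinimide, O=C1CCC(=O)N1Br
Why: Electrophilic α-bromination of the lactone enolate, bromine entering anti to the C4 aryl group (3,4-trans); the new centre is only a relay, since it is inverted in step 5 and erased in step 6.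

Step 5
Reactants: 7 (3S,4R)-7-(benzyloxy)-4-[3,5-bis(benzyloxy)phenyl]-3-bromo-2-oxo-3,4-dihydro-2H-chromen-5-yl trifluoromethanesulfonate
Product: 8 (2R,3R)-6-(benzyloxy)-3-[3,5-bis(benzyloxy)phenyl]-4-(triflyloxy)-2,3-dihydro-1-benzofuran-2-carboxylic acid (2,3-trans)
Conditions: LiOH (2.2 equiv), THF/H2O, 0 °C to rt; then aq. HCl
Reagents that add atoms: lithium hydroxide, [Li+].[OH-]
Why: Alkaline ring contraction of a 3-halo-3,4-dihydrocoumarin, the dihydro counterpart of the Perkin coumarin-to-benzofuran rearrangement: hydroxide opens the aryl ester and the freed phenoxide displaces bromide 5-exo-tet with inversion, so that the trans bromolactone should give the trans 2,3-dihydrobenzofuran-2-carboxylic acid with C3 untouched.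

Step 6
Reactants: 8 (2R,3R)-6-(benzyloxy)-3-[3,5-bis(benzyloxy)phenyl]-4-(triflyloxy)-2,3-dihydro-1-benzofuran-2-carboxylic acid; 9 1-(benzyloxy)-4-bromobenzene
Product: 10 (2R,3R)-6-(benzyloxy)-2-[4-(benzyloxy)phenyl]-3-[3,5-bis(benzyloxy)phenyl]-2,3-dihydro-1-benzofuran-4-yl trifluoromethanesulfonate (2,3-trans)
Conditions: Ir[dF(CF3)ppy]2(dtbbpy)PF6 (1 mol%), NiCl2·glyme (10 mol%), dtbbpy (15 mol%), Cs2CO3, DMF, blue LEDs, rt
Reagents that add atoms: none
Why: Photoredox/nickel decarboxylative arylation of a cyclic α-oxy acid with an aryl bromide; the planar C2 radical is arylated anti to the C3 aryl group, which sets C2 as R (2,3-trans), and nickel should insert into the unhindered bromide, present in excess, in preference to the hindered electron-rich triflate.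

Step 7
Reactants: 10 (2R,3R)-6-(benzyloxy)-2-[4-(benzyloxy)phenyl]-3-[3,5-bis(benzyloxy)phenyl]-2,3-dihydro-1-benzofuran-4-yl trifluoromethanesulfonate
Product: 12 2,4-bis(benzyloxy)-6-DBF-benzaldehyde, via iminium chloride 11 (not isolated)
Conditions: POCl3, DMF, 0 to 60 °C; then aq. NaOAc
Reagents that add atoms: N,N-dimethylformamide, CN(C)C=O; water, O
Why: Vilsmeier–Haack formylation; ring B, the only ring with two alkoxy groups and no sulfonate, should be attacked para to one benzyloxy group and ortho to the other, at either of its two equivalent positions beside the benzylic carbon (as in orcinol ethers), and the iminium salt is hydrolysed on work-up.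

Step 8
Reactants: 12 2,4-bis(benzyloxy)-6-DBF-benzaldehyde
Product: 13 4-(benzyloxy)-2-hydroxy-6-DBF-benzaldehyde
Conditions: MgBr2·OEt2 (3 equiv), toluene/Et2O, 70 °C; then aq. HCl
Reagents that add atoms: none
Why: Chelation-controlled dealkylation: magnesium held between the aldehyde oxygen and the ortho ether oxygen activates only that benzyl ether for attack by bromide, so that the three other benzyl ethers should survive.

Step 9
Reactants: 13 4-(benzyloxy)-2-hydroxy-6-DBF-benzaldehyde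
Product: 14 7-(benzyloxy)-5-DBF-2H-chromen-2-one
Conditions: Ph3P=C=C=O (1.2 equiv), toluene, 90 °C
Reagents that add atoms: (triphenylphosphoranylidene)ketene, O=C=C=P(c1ccccc1)(c1ccccc1)c1ccccc1
Why: Coumarin synthesis with the ketenylidene ylide: the phenol adds to the cumulene and the ester ylide so formed closes on the neighbouring aldehyde by intramolecular Wittig olefination, which can give only the cis alkene of the lactone; this lactone is the temporary ring that carries the next three steps.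

Step 10
Reactants: 14 7-(benzyloxy)-5-DBF-2H-chromen-2-one; 15 [4-(benzyloxy)phenyl]boronic acid
Product: 16 (4R)-7-(benzyloxy)-4-[4-(benzyloxy)phenyl]-5-DBF-3,4-dihydro-2H-chromen-2-one
Conditions: Rh(acac)(C2H4)2 (5 mol%), (R)-SEGPHOS (5.5 mol%), dioxane/H2O 10:1, 80 °C
Reagents that add atoms: none
Why: Second Hayashi–Miyaura asymmetric 1,4-addition to a coumarin; the same (R)-ligand should again give the (R)-4-arylchroman-2-one (C7 of the target, R) under reagent control, the dihydrobenzofuran centres being remote from C4.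

Step 11
Reactants: 16 (4R)-7-(benzyloxy)-4-[4-(benzyloxy)phenyl]-5-DBF-3,4-dihydro-2H-chromen-2-one
Product: 18 (3S,4R)-7-(benzyloxy)-4-[4-(benzyloxy)phenyl]-3-hydroxy-5-DBF-3,4-dihydro-2H-chromen-2-one (3,4-trans), via sodium enolate 17 (not isolated)
Conditions: NaN(SiMe3)2, THF, −78 °C; then 2-(phenylsulfonyl)-3-phenyloxaziridine, −78 °C; NH4Cl
Reagents that add atoms: 2-(phenylsulfonyl)-3-phenyloxaziridine, O=S(=O)(N1OC1c1ccccc1)c1ccccc1
Why: Davis α-hydroxylation of the lactone enolate with the N-sulfonyloxaziridine, oxygen entering anti to the C4 aryl group to give the 3,4-trans alcohol, in which the C4 hydrogen is syn to the hydroxyl group.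

Step 12
Reactants: 18 (3S,4R)-7-(benzyloxy)-4-[4-(benzyloxy)phenyl]-3-hydroxy-5-DBF-3,4-dihydro-2H-chromen-2-one; 19 4-hydroxybenzaldehyde
Product: 20 4-{[(3R,4R)-7-(benzyloxy)-4-[4-(benzyloxy)phenyl]-5-DBF-2-oxo-3,4-dihydro-2H-chromen-3-yl]oxy}benzaldehyde (3,4-cis)
Conditions: PPh3, DIAD, THF, 0 °C to rt
Reagents that add atoms: none
Why: Mitsunobu etherification of an α-hydroxy lactone with an acidic phenol (SN2 with inversion, hence 3,4-cis); because the C4 hydrogen of the trans alcohol cannot become antiperiplanar to the leaving group within the ring, E2 loss to the coumarin should not compete.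

Step 13
Reactants: 20 4-{[(3R,4R)-7-(benzyloxy)-4-[4-(benzyloxy)phenyl]-5-DBF-2-oxo-3,4-dihydro-2H-chromen-3-yl]oxy}benzaldehyde
Product: 22 (2R,3R)-3-[2,4-bis(benzyloxy)-6-DBF-phenyl]-3-[4-(benzyloxy)phenyl]-2-(4-formylphenoxy)propanoic acid, via ring-opened disodium salt 21 (not isolated)
Conditions: NaOH (aq, 4 equiv), THF, 0 °C to rt; then BnBr, Bu4NBr, 40 °C; then aq. HCl
Reagents that add atoms: sodium hydroxide, [Na+].[OH-]; benzyl bromide, BrCc1ccccc1
Why: Saponification of the aryl ester followed by phase-transfer O-benzylation of the phenoxide (any benzyl ester formed is cleaved again by the excess hydroxide); the temporary lactone is thereby opened, O8 is protected like the other phenols and the carboxylic acid needed for step 14 is set free.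

Step 14
Reactants: 22 (2R,3R)-3-[2,4-bis(benzyloxy)-6-DBF-phenyl]-3-[4-(benzyloxy)phenyl]-2-(4-formylphenoxy)propanoic acid
Product: 23 4-{[(1R,6S,7R,11bR)-4,8,10-tris(benzyloxy)-1,7-bis[4-(benzyloxy)phenyl]-1,6,7,11b-tetrahydrobenzo[6,7]cyclohepta[1,2,3-cd][1]benzofuran-6-yl]oxy}benzaldehyde
Conditions: Ir[dF(CF3)ppy]2(dtbbpy)PF6 (2 mol%), NiCl2·glyme (20 mol%), dtbbpy (25 mol%), Cs2CO3 (2 equiv), DMF (5 mM), blue LEDs, 30 °C
Reagents that add atoms: none
Why: Proposed new method: excited Ir[dF(CF3)ppy]2(dtbbpy)PF6 oxidises the cesium carboxylate, CO2 is lost, and the α-aryloxyalkyl radical at C6 (stabilised by the ether oxygen) is captured by the arylnickel species formed by insertion of zerovalent nickel into the C5a–OTf bond; reductive elimination from the trivalent aryl(alkyl)nickel makes the C5a–C6 bond. The closest known reaction types are the intermolecular photoredox/nickel decarboxylative arylation of α-oxy acids with aryl halides (as in step 6) and the nickel/photoredox coupling of alkyl radicals with aryl triflates, here joined within one molecule. The seven-membered ring closes by C(sp2)–C(sp3) reductive elimination from an eight-membered nickelacycle, not by radical attack on the arene, which is why C5a, meta to both oxygens of ring D, can be used. The C2 centre of acid 22 is erased in the planar radical, and the new C6 centre (S) is set by the ring: radical capture at nickel is reversible, and the nickelacycle that eliminates should carry the aryloxy group trans to the C7 aryl group and pseudo-equatorial on the forming dibenzosuberane-type ring, C7 and the dihydrobenzofuran centres being fixed. The step needs ring closure to outrun reduction or dimerisation of the radical, which high dilution and the short diarylmethane hinge between the two reacting carbons should secure, and it needs the triflate to be the only site for nickel, which holds because no other halide or sulfonate is present and the aldehyde and benzyl ethers are inert.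

Step 15
Reactants: 23 4-{[(1R,6S,7R,11bR)-4,8,10-tris(benzyloxy)-1,7-bis[4-(benzyloxy)phenyl]-1,6,7,11b-tetrahydrobenzo[6,7]cyclohepta[1,2,3-cd][1]benzofuran-6-yl]oxy}benzaldehyde
Product: 24 (1R,6S,7R,11bR)-4,8,10-tris(benzyloxy)-1,7-bis[4-(benzyloxy)phenyl]-6-(4-ethynylphenoxy)-1,6,7,11b-tetrahydrobenzo[6,7]cyclohepta[1,2,3-cd][1]benzofuran
Conditions: dimethyl (1-diazo-2-oxopropyl)phosphonate, K2CO3, MeOH/THF, rt
Reagents that add atoms: dimethyl (1-diazo-2-oxopropyl)phosphonate, COP(=O)(OC)C(=[N+]=[N-])C(C)=O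
Why: Ohira–Bestmann variant of the Seyferth–Gilbert homologation converts the aryl aldehyde into the terminal alkyne under mild base that should leave the benzylic aryl ether and all stereocentres untouched.

Step 16
Reactants: 24 (1R,6S,7R,11bR)-4,8,10-tris(benzyloxy)-1,7-bis[4-(benzyloxy)phenyl]-6-(4-ethynylphenoxy)-1,6,7,11b-tetrahydrobenzo[6,7]cyclohepta[1,2,3-cd][1]benzofuran; 10 (2R,3R)-6-(benzyloxy)-2-[4-(benzyloxy)phenyl]-3-[3,5-bis(benzyloxy)phenyl]-2,3-dihydro-1-benzofuran-4-yl trifluoromethanesulfonate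
Product: 25 (1R,6S,7R,11bR)-4,8,10-tris(benzyloxy)-1,7-bis[4-(benzyloxy)phenyl]-6-[4-({(2R,3R)-6-(benzyloxy)-2-[4-(benzyloxy)phenyl]-3-[3,5-bis(benzyloxy)phenyl]-2,3-dihydro-1-benzofuran-4-yl}ethynyl)phenoxy]-1,6,7,11b-tetrahydrobenzo[6,7]cyclohepta[1,2,3-cd][1]benzofuran
Conditions: Pd(PPh3)4 (5 mol%), CuI (10 mol%), Et3N, DMF, 70 °C
Reagents that add atoms: none
Why: Sonogashira coupling of a terminal arylalkyne with an aryl triflate joins the two halves; the alkyne partner has no sulfonate left after step 14, so the second molecule of 10 can react only at its C4 triflate.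

Step 17
Reactants: 25 (the nona-benzyl ether diarylalkyne of step 16)
Product: 26 5-{(2R,3R)-6-hydroxy-2-(4-hydroxyphenyl)-4-[(4-{[(1R,6S,7R,11bR)-4,8,10-trihydroxy-1,7-bis(4-hydroxyphenyl)-1,6,7,11b-tetrahydrobenzo[6,7]cyclohepta[1,2,3-cd][1]benzofuran-6-yl]oxy}phenyl)ethynyl]-2,3-dihydro-1-benzofuran-3-yl}benzene-1,3-diol
Conditions: BCl3 (1 M in CH2Cl2, excess), pentamethylbenzene, CH2Cl2, −78 °C; then MeOH
Reagents that add atoms: none
Why: Lewis-acid debenzylation with pentamethylbenzene as a non-basic benzyl cation scavenger should remove the nine primary benzyl ethers at −78 °C faster than the secondary aryl ether at C6 can ionise (its cation is destabilised by the two meta oxygens of ring D), and it is run before the acid-sensitive cis-stilbene exists.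

Step 18
Reactants: 26 (the nonaphenol diarylalkyne of step 17)
Product: 27 5-{(2R,3R)-6-hydroxy-2-(4-hydroxyphenyl)-4-[(Z)-2-(4-{[(1R,6S,7R,11bR)-4,8,10-trihydroxy-1,7-bis(4-hydroxyphenyl)-1,6,7,11b-tetrahydrobenzo[6,7]cyclohepta[1,2,3-cd][1]benzofuran-6-yl]oxy}phenyl)ethenyl]-2,3-dihydro-1-benzofuran-3-yl}benzene-1,3-diol (CNP0354678.1)
Conditions: H2 (1 atm), Pd/CaCO3 poisoned with Pb(OAc)2, quinoline, EtOAc/MeOH, rt
Reagents that add atoms: none
Why: Lindlar-type semi-hydrogenation: syn delivery of hydrogen on the poisoned palladium surface should give the Z-alkene and stop there, and the benzylic C–O bonds are not hydrogenolysed on this catalyst.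

**Compound list**

1 | 5,7-dihydroxy-2H-chromen-2-one | O=C1C=Cc2c(O)cc(O)cc2O1 | starting material
2 | 7-(benzyloxy)-5-hydroxy-2H-chromen-2-one | O=C1C=Cc2c(O)cc(OCc3ccccc3)cc2O1 | intermediate
3 | 7-(benzyloxy)-2-oxo-2H-chromen-5-yl trifluoromethanesulfonate | O=C1C=Cc2c(OS(=O)(=O)C(F)(F)F)cc(OCc3ccccc3)cc2O1 | intermediate
4 | [3,5-bis(benzyloxy)phenyl]boronic acid | OB(O)c1cc(OCc2ccccc2)cc(OCc2ccccc2)c1 | starting material
5 | (4R)-7-(benzyloxy)-4-[3,5-bis(benzyloxy)phenyl]-2-oxo-3,4-dihydro-2H-chromen-5-yl trifluoromethanesulfonate | O=S(=O)(Oc1cc(OCc9ccccc9)cc2c1[C@@H](c8cc(OCc9ccccc9)cc(OCc9ccccc9)c8)CC(=O)O2)C(F)(F)F | intermediate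
6 | lithium enolate of 5: lithium (4R)-7-(benzyloxy)-4-[3,5-bis(benzyloxy)phenyl]-5-(triflyloxy)-4H-chromen-2-olate | O=S(=O)(Oc1cc(OCc9ccccc9)cc2c1[C@@H](c8cc(OCc9ccccc9)cc(OCc9ccccc9)c8)C=C([O-])O2)C(F)(F)F.[Li+] | intermediate
7 | (3S,4R)-7-(benzyloxy)-4-[3,5-bis(benzyloxy)phenyl]-3-bromo-2-oxo-3,4-dihydro-2H-chromen-5-yl trifluoromethanesulfonate | O=S(=O)(Oc1cc(OCc9ccccc9)cc2c1[C@@H](c8cc(OCc9ccccc9)cc(OCc9ccccc9)c8)[C@H](Br)C(=O)O2)C(F)(F)F | intermediate
8 | (2R,3R)-6-(benzyloxy)-3-[3,5-bis(benzyloxy)phenyl]-4-(triflyloxy)-2,3-dihydro-1-benzofuran-2-carboxylic acid | O=S(=O)(Oc1cc(OCc9ccccc9)cc2c1[C@@H](c8cc(OCc9ccccc9)cc(OCc9ccccc9)c8)[C@H](C(=O)O)O2)C(F)(F)F | intermediate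
9 | 1-(benzyloxy)-4-bromobenzene | Brc1ccc(OCc2ccccc2)cc1 | starting material
10 | (2R,3R)-6-(benzyloxy)-2-[4-(benzyloxy)phenyl]-3-[3,5-bis(benzyloxy)phenyl]-2,3-dihydro-1-benzofuran-4-yl trifluoromethanesulfonate | O=S(=O)(Oc1cc(OCc9ccccc9)cc2c1[C@@H](c8cc(OCc9ccccc9)cc(OCc9ccccc9)c8)[C@H](c8ccc(OCc9ccccc9)cc8)O2)C(F)(F)F | intermediate
11 | N-{[2,4-bis(benzyloxy)-6-DBF-phenyl]methylidene}-N-methylmethanaminium chloride | O=S(=O)(Oc1cc(OCc9ccccc9)cc2c1[C@@H](c8cc(OCc9ccccc9)cc(OCc9ccccc9)c8C=[N+](C)C)[C@H](c8ccc(OCc9ccccc9)cc8)O2)C(F)(F)F.[Cl-] | intermediate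
12 | 2,4-bis(benzyloxy)-6-DBF-benzaldehyde | O=S(=O)(Oc1cc(OCc9ccccc9)cc2c1[C@@H](c8cc(OCc9ccccc9)cc(OCc9ccccc9)c8C=O)[C@H](c8ccc(OCc9ccccc9)cc8)O2)C(F)(F)F | intermediate
13 | 4-(benzyloxy)-2-hydroxy-6-DBF-benzaldehyde | O=S(=O)(Oc1cc(OCc9ccccc9)cc2c1[C@@H](c8cc(OCc9ccccc9)cc(O)c8C=O)[C@H](c8ccc(OCc9ccccc9)cc8)O2)C(F)(F)F | intermediate
14 | 7-(benzyloxy)-5-DBF-2H-chromen-2-one | O=S(=O)(Oc1cc(OCc9ccccc9)cc2c1[C@@H](c8cc(OCc9ccccc9)cc7OC(=O)C=Cc87)[C@H](c8ccc(OCc9ccccc9)cc8)O2)C(F)(F)F | intermediate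
15 | [4-(benzyloxy)phenyl]boronic acid | OB(O)c1ccc(OCc2ccccc2)cc1 | starting material
16 | (4R)-7-(benzyloxy)-4-[4-(benzyloxy)phenyl]-5-DBF-3,4-dihydro-2H-chromen-2-one | O=S(=O)(Oc1cc(OCc9ccccc9)cc2c1[C@@H](c8cc(OCc9ccccc9)cc7OC(=O)C[C@H](c6ccc(OCc9ccccc9)cc6)c87)[C@H](c8ccc(OCc9ccccc9)cc8)O2)C(F)(F)F | intermediate
17 | sodium enolate of 16: sodium (4R)-7-(benzyloxy)-4-[4-(benzyloxy)phenyl]-5-DBF-4H-chromen-2-olate | O=S(=O)(Oc1cc(OCc9ccccc9)cc2c1[C@@H](c8cc(OCc9ccccc9)cc7OC([O-])=C[C@H](c6ccc(OCc9ccccc9)cc6)c87)[C@H](c8ccc(OCc9ccccc9)cc8)O2)C(F)(F)F.[Na+] | intermediate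
18 | (3S,4R)-7-(benzyloxy)-4-[4-(benzyloxy)phenyl]-3-hydroxy-5-DBF-3,4-dihydro-2H-chromen-2-one | O=S(=O)(Oc1cc(OCc9ccccc9)cc2c1[C@@H](c8cc(OCc9ccccc9)cc7OC(=O)[C@@H](O)[C@H](c6ccc(OCc9ccccc9)cc6)c87)[C@H](c8ccc(OCc9ccccc9)cc8)O2)C(F)(F)F | intermediate
19 | 4-hydroxybenzaldehyde | O=Cc1ccc(O)cc1 | starting material
20 | 4-{[(3R,4R)-7-(benzyloxy)-4-[4-(benzyloxy)phenyl]-5-DBF-2-oxo-3,4-dihydro-2H-chromen-3-yl]oxy}benzaldehyde | O=S(=O)(Oc1cc(OCc9ccccc9)cc2c1[C@@H](c8cc(OCc9ccccc9)cc7OC(=O)[C@H](Oc5ccc(C=O)cc5)[C@H](c6ccc(OCc9ccccc9)cc6)c87)[C@H](c8ccc(OCc9ccccc9)cc8)O2)C(F)(F)F | intermediate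
21 | disodium (2R,3R)-3-[4-(benzyloxy)-2-oxido-6-DBF-phenyl]-3-[4-(benzyloxy)phenyl]-2-(4-formylphenoxy)propanoate | O=S(=O)(Oc1cc(OCc9ccccc9)cc2c1[C@@H](c8cc(OCc9ccccc9)cc([O-])c8[C@@H](c6ccc(OCc9ccccc9)cc6)[C@@H](Oc5ccc(C=O)cc5)C([O-])=O)[C@H](c8ccc(OCc9ccccc9)cc8)O2)C(F)(F)F.[Na+].[Na+] | intermediate
22 | (2R,3R)-3-[2,4-bis(benzyloxy)-6-DBF-phenyl]-3-[4-(benzyloxy)phenyl]-2-(4-formylphenoxy)propanoic acid | O=S(=O)(Oc1cc(OCc9ccccc9)cc2c1[C@@H](c8cc(OCc9ccccc9)cc(OCc9ccccc9)c8[C@@H](c6ccc(OCc9ccccc9)cc6)[C@@H](Oc5ccc(C=O)cc5)C(=O)O)[C@H](c8ccc(OCc9ccccc9)cc8)O2)C(F)(F)F | intermediate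
23 | 4-{[(1R,6S,7R,11bR)-4,8,10-tris(benzyloxy)-1,7-bis[4-(benzyloxy)phenyl]-1,6,7,11b-tetrahydrobenzo[6,7]cyclohepta[1,2,3-cd][1]benzofuran-6-yl]oxy}benzaldehyde | c9ccccc9COc1ccc([C@@H]2c3c(OCc9ccccc9)cc(OCc9ccccc9)cc3[C@@H]3c4c(cc(OCc9ccccc9)cc4[C@H]2Oc2ccc(C=O)cc2)O[C@H]3c2ccc(OCc9ccccc9)cc2)cc1 | intermediate
24 | (1R,6S,7R,11bR)-4,8,10-tris(benzyloxy)-1,7-bis[4-(benzyloxy)phenyl]-6-(4-ethynylphenoxy)-1,6,7,11b-tetrahydrobenzo[6,7]cyclohepta[1,2,3-cd][1]benzofuran | c9ccccc9COc1ccc([C@@H]2c3c(OCc9ccccc9)cc(OCc9ccccc9)cc3[C@@H]3c4c(cc(OCc9ccccc9)cc4[C@H]2Oc2ccc(C#C)cc2)O[C@H]3c2ccc(OCc9ccccc9)cc2)cc1 | intermediate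
25 | (1R,6S,7R,11bR)-4,8,10-tris(benzyloxy)-1,7-bis[4-(benzyloxy)phenyl]-6-[4-({(2R,3R)-6-(benzyloxy)-2-[4-(benzyloxy)phenyl]-3-[3,5-bis(benzyloxy)phenyl]-2,3-dihydro-1-benzofuran-4-yl}ethynyl)phenoxy]-1,6,7,11b-tetrahydrobenzo[6,7]cyclohepta[1,2,3-cd][1]benzofuran | c9ccccc9COc1ccc([C@@H]2c3c(OCc9ccccc9)cc(OCc9ccccc9)cc3[C@@H]3c4c(cc(OCc9ccccc9)cc4[C@H]2Oc2ccc(C#Cc4cc(OCc9ccccc9)cc5c4[C@@H](c4cc(OCc9ccccc9)cc(OCc9ccccc9)c4)[C@H](c4ccc(OCc9ccccc9)cc4)O5)cc2)O[C@H]3c2ccc(OCc9ccccc9)cc2)cc1 | intermediate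
26 | 5-{(2R,3R)-6-hydroxy-2-(4-hydroxyphenyl)-4-[(4-{[(1R,6S,7R,11bR)-4,8,10-trihydroxy-1,7-bis(4-hydroxyphenyl)-1,6,7,11b-tetrahydrobenzo[6,7]cyclohepta[1,2,3-cd][1]benzofuran-6-yl]oxy}phenyl)ethynyl]-2,3-dihydro-1-benzofuran-3-yl}benzene-1,3-diol | Oc1ccc([C@@H]2c3c(O)cc(O)cc3[C@@H]3c4c(cc(O)cc4[C@H]2Oc2ccc(C#Cc4cc(O)cc5c4[C@@H](c4cc(O)cc(O)c4)[C@H](c4ccc(O)cc4)O5)cc2)O[C@H]3c2ccc(O)cc2)cc1 | intermediate
27 | 5-{(2R,3R)-6-hydroxy-2-(4-hydroxyphenyl)-4-[(Z)-2-(4-{[(1R,6S,7R,11bR)-4,8,10-trihydroxy-1,7-bis(4-hydroxyphenyl)-1,6,7,11b-tetrahydrobenzo[6,7]cyclohepta[1,2,3-cd][1]benzofuran-6-yl]oxy}phenyl)ethenyl]-2,3-dihydro-1-benzofuran-3-yl}benzene-1,3-diol (CNP0354678.1) | Oc1ccc([C@@H]2c3c(O)cc(O)cc3[C@@H]3c4c(cc(O)cc4[C@H]2Oc2ccc(/C=C\c4cc(O)cc5c4[C@@H](c4cc(O)cc(O)c4)[C@H](c4ccc(O)cc4)O5)cc2)O[C@H]3c2ccc(O)cc2)cc1 | target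

**Step count and risks**

Total step count: 18.
Longest linear sequence: 18 steps (1 → 2 → 3 → 5 → 7 → 8 → 10 → 12 → 13 → 14 → 16 → 18 → 20 → 22 → 23 → 24 → 25 → 26 → 27); compound 10 enters a second time in step 16.

Three steps most likely to fail:

1. Step 14 (bears the label "Proposed new method:"). What may go wrong: insertion of nickel into the hindered triflate may be too slow, so that the radical is reduced or oxidised before it is captured, or the ring may close with poor selectivity at C6. Fallback with known chemistry, setting out from 18 and returning at 23: the ring is closed by polar addition of the aryl carbon to an aldehyde, and the ether is made afterwards. Lactone 18 is opened and O-benzylated as in step 13 (NaOH; BnBr) to (2S,3R)-3-[2,4-bis(benzyloxy)-6-DBF-phenyl]-3-[4-(benzyloxy)phenyl]-2-hydroxypropanoic acid F1. Oxidative decarboxylation of this α-hydroxy acid with Pb(OAc)4 (CH2Cl2, 0 °C) should give (2R)-2-[2,4-bis(benzyloxy)-6-DBF-phenyl]-2-[4-(benzyloxy)phenyl]acetaldehyde F2. An intramolecular Nozaki–Hiyama–Kishi reaction (CrCl2, NiCl2 5 mol%, DMF, rt) adds C5a to the aldehyde; with the aldehyde oxygen turned away from the C7 aryl group it should give the 6,7-trans alcohol (1R,6S,7R,11bR)-4,8,10-tris(benzyloxy)-1,7-bis[4-(benzyloxy)phenyl]-1,6,7,11b-tetrahydrobenzo[6,7]cyclohepta[1,2,3-cd][1]benzofuran-6-ol F3. Its potassium alkoxide (KN(SiMe3)2, DMF, 0 °C) displaces fluoride from 4-fluorobenzaldehyde (SNAr, retention at C6) to give 23.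

2. Step 10. What may go wrong: insertion of the coumarin C3=C4 bond into the aryl–rhodium bond may be blocked by the peri DBF group, so that the boronic acid is only protodeboronated, or the ligand and the substrate stereocentres may be mismatched. Fallback, setting out from 13 and returning at 16: the aryl group is introduced by 1,2-addition and the stereocentre by hydride. Aldehyde 13 with 4-(benzyloxy)phenylmagnesium bromide (2.2 equiv, THF, −40 °C) should give [4-(benzyloxy)-2-hydroxy-6-DBF-phenyl][4-(benzyloxy)phenyl]methanol F4 (both epimers at the carbinol carbon). MnO2 (CH2Cl2, rt) should give [4-(benzyloxy)-2-hydroxy-6-DBF-phenyl][4-(benzyloxy)phenyl]methanone F5. Ph3P=C=C=O (toluene, 110 °C) should give 7-(benzyloxy)-4-[4-(benzyloxy)phenyl]-5-DBF-2H-chromen-2-one F6. Asymmetric conjugate reduction with CuH generated from Cu(OAc)2, (R)-DTBM-SEGPHOS and (EtO)2MeSiH (t-BuOH, toluene, rt) then gives 16; the ligand enantiomer is kept or exchanged according to the face of hydride delivery.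

3. Step 7. What may go wrong: poor site selectivity of the electrophilic substitution (attack between the two benzyloxy groups of ring B or on ring D), or low conversion beside the bulky benzylic carbon. Fallback, setting out from 10 and returning at 12: a smaller electrophile is used and the carbon is added by cross-coupling. NBS (MeCN, 0 °C), which enters 3,5-dialkoxyphenyl rings para to one alkoxy group, should give (2R,3S)-6-(benzyloxy)-2-[4-(benzyloxy)phenyl]-3-[3,5-bis(benzyloxy)-2-bromophenyl]-2,3-dihydro-1-benzofuran-4-yl trifluoromethanesulfonate F7 (same geometry as 10; the descriptor at C3 changes with the bromine). Suzuki–Miyaura coupling with vinylboronic acid pinacol ester under Pd2(dba)3/P(t-Bu)3 and KF in THF, a system that reacts with the aryl bromide in preference to the aryl triflate, should give (2R,3R)-6-(benzyloxy)-2-[4-(benzyloxy)phenyl]-3-[3,5-bis(benzyloxy)-2-ethenylphenyl]-2,3-dihydro-1-benzofuran-4-yl trifluoromethanesulfonate F8. Lemieux–Johnson cleavage (OsO4 cat., NaIO4, 2,6-lutidine, dioxane/H2O) gives 12.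

**Further compounds**

F1 | step 14 | (2S,3R)-3-[2,4-bis(benzyloxy)-6-DBF-phenyl]-3-[4-(benzyloxy)phenyl]-2-hydroxypropanoic acid | O=S(=O)(Oc1cc(OCc9ccccc9)cc2c1[C@@H](c8cc(OCc9ccccc9)cc(OCc9ccccc9)c8[C@@H](c6ccc(OCc9ccccc9)cc6)[C@H](O)C(=O)O)[C@H](c8ccc(OCc9ccccc9)cc8)O2)C(F)(F)F
F2 | step 14 | (2R)-2-[2,4-bis(benzyloxy)-6-DBF-phenyl]-2-[4-(benzyloxy)phenyl]acetaldehyde | O=S(=O)(Oc1cc(OCc9ccccc9)cc2c1[C@@H](c8cc(OCc9ccccc9)cc(OCc9ccccc9)c8[C@@H](c6ccc(OCc9ccccc9)cc6)C=O)[C@H](c8ccc(OCc9ccccc9)cc8)O2)C(F)(F)F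
F3 | step 14 | (1R,6S,7R,11bR)-4,8,10-tris(benzyloxy)-1,7-bis[4-(benzyloxy)phenyl]-1,6,7,11b-tetrahydrobenzo[6,7]cyclohepta[1,2,3-cd][1]benzofuran-6-ol | c9ccccc9COc1ccc([C@@H]2c3c(OCc9ccccc9)cc(OCc9ccccc9)cc3[C@@H]3c4c(cc(OCc9ccccc9)cc4[C@H]2O)O[C@H]3c2ccc(OCc9ccccc9)cc2)cc1
F4 | step 10 | [4-(benzyloxy)-2-hydroxy-6-DBF-phenyl][4-(benzyloxy)phenyl]methanol (both carbinol epimers) | O=S(=O)(Oc1cc(OCc9ccccc9)cc2c1[C@@H](c8cc(OCc9ccccc9)cc(O)c8C(O)c6ccc(OCc9ccccc9)cc6)[C@H](c8ccc(OCc9ccccc9)cc8)O2)C(F)(F)F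
F5 | step 10 | [4-(benzyloxy)-2-hydroxy-6-DBF-phenyl][4-(benzyloxy)phenyl]methanone | O=S(=O)(Oc1cc(OCc9ccccc9)cc2c1[C@@H](c8cc(OCc9ccccc9)cc(O)c8C(=O)c6ccc(OCc9ccccc9)cc6)[C@H](c8ccc(OCc9ccccc9)cc8)O2)C(F)(F)F
F6 | step 10 | 7-(benzyloxy)-4-[4-(benzyloxy)phenyl]-5-DBF-2H-chromen-2-one | O=S(=O)(Oc1cc(OCc9ccccc9)cc2c1[C@@H](c8cc(OCc9ccccc9)cc7OC(=O)C=C(c6ccc(OCc9ccccc9)cc6)c87)[C@H](c8ccc(OCc9ccccc9)cc8)O2)C(F)(F)F
F7 | step 7 | (2R,3S)-6-(benzyloxy)-2-[4-(benzyloxy)phenyl]-3-[3,5-bis(benzyloxy)-2-bromophenyl]-2,3-dihydro-1-benzofuran-4-yl trifluoromethanesulfonate | O=S(=O)(Oc1cc(OCc9ccccc9)cc2c1[C@@H](c8cc(OCc9ccccc9)cc(OCc9ccccc9)c8Br)[C@H](c8ccc(OCc9ccccc9)cc8)O2)C(F)(F)F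
F8 | step 7 | (2R,3R)-6-(benzyloxy)-2-[4-(benzyloxy)phenyl]-3-[3,5-bis(benzyloxy)-2-ethenylphenyl]-2,3-dihydro-1-benzofuran-4-yl trifluoromethanesulfonate | O=S(=O)(Oc1cc(OCc9ccccc9)cc2c1[C@@H](c8cc(OCc9ccccc9)cc(OCc9ccccc9)c8C=C)[C@H](c8ccc(OCc9ccccc9)cc8)O2)C(F)(F)F
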